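## Retrosynthetic overview

- Target 13 comes from 12 by removing two MOM ethers; ring C of 12 is closed last, by forming the O1–C2 bond.
- 12 comes in one operation from the open-chain (αR,βS)-chalcone epoxide 9, in which O1 is stored as a 1,1-dimethylallyl ether. A [3,3] shift moves that five-carbon unit to C8 as the prenyl group and frees O1, which then opens the strained oxirane at benzylic C2 with inversion.
- Enabling feature: on ring A the prenyl-bearing C8 is ortho to C8a–O1, so a single O-allyl group holds both the C8 substituent and the masked O1 nucleophile. C2 (benzylic) and C3 (oxygenated) are vicinal, so both stereocentres can be stored in a trans-oxirane made from an E-enone.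
- 9 comes from E-chalcone 8 (Juliá–Colonna epoxidation), and 8 from the Claisen–Schmidt union of acetophenone 4 and aldehyde 7.
- 4 comes from 2,4-dihydroxyacetophenone 1 (MOM, copper-catalysed tert-propargylation, Lindlar); 7 from 3,5-dibromo-4-hydroxybenzaldehyde 5 (MOM, double Stille prenylation). Rings A and B are bought; ring C is the only ring formed.

Key step: step 8

Remark: read from the SMILES, the target is the 2,3-trans (2R,3R)-dihydroflavonol. Poly-L-leucine is assumed to give the (αR,βS) epoxide with chalcone 8, as it does with the parent chalcone.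

## Route

Step 1
Reactants: 1 1-(2,4-dihydroxyphenyl)ethanone
Product: 2 1-[2-hydroxy-4-(methoxymethoxy)phenyl]ethanone
Conditions: MOMCl (1.1 equiv), K2CO3, acetone, 0 °C → rt
Reagents that add atoms: chloromethyl methyl ether, COCCl
Why: Williamson etherification should take only the 4-OH, because the 2-OH is tied up in a hydrogen bond to the acetyl group and is far less nucleophilic.

Step 2
Reactants: 2 1-[2-hydroxy-4-(methoxymethoxy)phenyl]ethanone
Product: 3 1-[4-(methoxymethoxy)-2-(2-methylbut-3-yn-2-yloxy)phenyl]ethanone
Conditions: 3-chloro-3-methylbut-1-yne, CuCl2·2H2O (1 mol %), DBU, MeCN, 0 °C → rt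
Reagents that add atoms: 3-chloro-3-methylbut-1-yne, CC(C)(Cl)C#C
Why: Copper-catalysed propargylic etherification of phenols with tertiary propargylic chlorides makes hindered aryl tert-propargyl ethers at a temperature where the ether does not yet cyclise to a chromene.

Step 3
Reactants: 3 1-[4-(methoxymethoxy)-2-(2-methylbut-3-yn-2-yloxy)phenyl]ethanone
Product: 4 1-[4-(methoxymethoxy)-2-(2-methylbut-3-en-2-yloxy)phenyl]ethanone
Conditions: H2 (1 atm), Lindlar catalyst (Pd/CaCO3 poisoned with Pb(OAc)2), quinoline, EtOAc, rt
Reagents that add atoms: none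
Why: Lindlar semihydrogenation should stop at the terminal alkene and leave the aryl ketone and the MOM ether alone, the standard way to aryl 1,1-dimethylallyl ethers.

Step 4
Reactants: 5 3,5-dibromo-4-hydroxybenzaldehyde
Product: 6 3,5-dibromo-4-(methoxymethoxy)benzaldehyde
Conditions: MOMCl, K2CO3, acetone, rt
Reagents that add atoms: chloromethyl methyl ether, COCCl
Why: Williamson etherification of an acidic phenol with a very reactive electrophile should tolerate the two flanking bromines and the aldehyde.

Step 5
Reactants: 6 3,5-dibromo-4-(methoxymethoxy)benzaldehyde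
Product: 7 4-(methoxymethoxy)-3,5-bis(3-methylbut-2-enyl)benzaldehyde
Conditions: tributyl(3-methylbut-2-enyl)stannane (2.4 equiv), Pd(PPh3)4 (10 mol %), DMF, 100 °C
Reagents that add atoms: tributyl(3-methylbut-2-en-1-yl)stannane, CCCC[Sn](CCCC)(CCCC)CC=C(C)C
Why: Twofold Stille coupling of an aryl bromide with the prenylstannane should give the linear prenyl arenes and, unlike allylzinc or allylboron reagents, the stannane does not add to the free aldehyde.

Step 6
Reactants: 4 1-[4-(methoxymethoxy)-2-(2-methylbut-3-en-2-yloxy)phenyl]ethanone; 7 4-(methoxymethoxy)-3,5-bis(3-methylbut-2-enyl)benzaldehyde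
Product: 8 (2E)-1-[4-(methoxymethoxy)-2-(2-methylbut-3-en-2-yloxy)phenyl]-3-[4-(methoxymethoxy)-3,5-bis(3-methylbut-2-enyl)phenyl]prop-2-en-1-one
Conditions: KOH, EtOH, 0 °C → rt
Reagents that add atoms: none
Why: Claisen–Schmidt aldol condensation with a non-enolisable aldehyde should give the E-enone under thermodynamic control, and at room temperature the tertiary allyl aryl ether does not yet rearrange.

Step 7
Reactants: 8 the E-chalcone
Product: 9 [(2R,3S)-3-[4-(methoxymethoxy)-3,5-bis(3-methylbut-2-enyl)phenyl]oxiran-2-yl][4-(methoxymethoxy)-2-(2-methylbut-3-en-2-yloxy)phenyl]methanone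
Conditions: poly-L-leucine, urea–H2O2, DBU, THF, rt
Reagents that add atoms: urea–hydrogen peroxide (delivers the epoxide oxygen), NC(N)=O.OO
Why: Juliá–Colonna epoxidation is a Weitz–Scheffer conjugate addition of hydroperoxide inside the helical L-peptide, which should select the enone face that leads to the (αR,βS) trans-epoxide while the isolated prenyl and vinyl alkenes stay inert to the nucleophilic oxidant.

Step 8
Reactants: 9 the (2R,3S)-epoxy ketone
Product: 12 (2R,3R)-3-hydroxy-7-(methoxymethoxy)-2-[4-(methoxymethoxy)-3,5-bis(3-methylbut-2-enyl)phenyl]-8-(3-methylbut-2-enyl)chroman-4-one, via Claisen ortho-dienone 10 (not isolated), via 2'-hydroxy-3'-prenyl epoxy ketone 11 (not isolated)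
Conditions: Eu(fod)3 (10 mol %), PhMe, 80 → 110 °C, sealed tube, base-washed glassware
Reagents that add atoms: none
Why: Proposed new method: the aryl 1,1-dimethylallyl ether, chelated to Eu(fod)3 through its ether and ketone oxygens, should undergo a [3,3]-sigmatropic (aromatic Claisen) shift to C3' of ring A (the future C8), giving dienone 10 that tautomerises to the hydrogen-bonded phenol 11, whose oxygen (the future O1) then opens the Lewis-acid-activated oxirane at the benzylic carbon in the same pot. The closest known reactions are the tandem Claisen rearrangement/6-endo cyclisation of ortho-acyl aryl allyl ethers to 8-allyl- and 8-prenylchromones, the Eu(fod)3-catalysed Claisen shift of aryl prenyl ethers that sit next to a carbonyl group, and the cyclisation of 2'-hydroxychalcone epoxides to trans-dihydroflavonols; what is new is their union in one operation with an enantioenriched epoxide as the trap. Ring C closes in the 6-endo-tet mode, since release of oxirane strain and the benzylic character of the attacked carbon favour it over 5-exo attack at the carbon next to the carbonyl, which would give a benzofuranone. C2 is set by backside attack, so the βS carbon becomes 2R and trans to the 3-OH, while C3 (αR) is carried over untouched. The step needs regioselectivity in the shift, secured because C1' carries the acyl group and C3' is the only free ortho position, and it needs invertive rather than ionising opening, secured because the ring B oxygen is a MOM ether twisted out of conjugation by its two flanking prenyl groups and because the nucleophile is delivered intramolecularly as soon as it forms. The phenol does not exist before the shift, which is why the epoxide can be made and handled under basic conditions beforehand.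

Step 9
Reactants: 12 the bis-MOM dihydroflavonol
Product: 13 (2R,3R)-3,7-dihydroxy-2-[4-hydroxy-3,5-bis(3-methylbut-2-enyl)phenyl]-8-(3-methylbut-2-enyl)chroman-4-one
Conditions: HCl (3 M aq), MeOH/THF, 40 °C
Reagents that add atoms: none
Why: Acid-catalysed acetal exchange should free both phenols under conditions mild enough that the ortho-prenyl phenols do not cyclise to chromans, and the trans-dihydroflavonol is the configurationally stable isomer in acid.

## Compound list

1 | 1-(2,4-dihydroxyphenyl)ethanone | CC(=O)c1ccc(O)cc1O | starting material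
2 | 1-[2-hydroxy-4-(methoxymethoxy)phenyl]ethanone | CC(=O)c1ccc(OCOC)cc1O | intermediate
3 | 1-[4-(methoxymethoxy)-2-(2-methylbut-3-yn-2-yloxy)phenyl]ethanone | CC(=O)c1ccc(OCOC)cc1OC(C)(C)C#C | intermediate
4 | 1-[4-(methoxymethoxy)-2-(2-methylbut-3-en-2-yloxy)phenyl]ethanone | CC(=O)c1ccc(OCOC)cc1OC(C)(C)C=C | intermediate
5 | 3,5-dibromo-4-hydroxybenzaldehyde | O=Cc1cc(Br)c(O)c(Br)c1 | starting material
6 | 3,5-dibromo-4-(methoxymethoxy)benzaldehyde | O=Cc1cc(Br)c(OCOC)c(Br)c1 | intermediate
7 | 4-(methoxymethoxy)-3,5-bis(3-methylbut-2-enyl)benzaldehyde | O=Cc1cc(CC=C(C)C)c(OCOC)c(CC=C(C)C)c1 | intermediate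
8 | (2E)-1-[4-(methoxymethoxy)-2-(2-methylbut-3-en-2-yloxy)phenyl]-3-[4-(methoxymethoxy)-3,5-bis(3-methylbut-2-enyl)phenyl]prop-2-en-1-one | C=CC(C)(C)Oc1cc(OCOC)ccc1C(=O)/C=C/c1cc(CC=C(C)C)c(OCOC)c(CC=C(C)C)c1 | intermediate
9 | [(2R,3S)-3-[4-(methoxymethoxy)-3,5-bis(3-methylbut-2-enyl)phenyl]oxiran-2-yl][4-(methoxymethoxy)-2-(2-methylbut-3-en-2-yloxy)phenyl]methanone | C=CC(C)(C)Oc1cc(OCOC)ccc1C(=O)[C@@H]1O[C@H]1c1cc(CC=C(C)C)c(OCOC)c(CC=C(C)C)c1 | intermediate
10 | Claisen ortho-dienone: the (2R,3S)-epoxy ketone of 9 in which ring A is a 5-(methoxymethoxy)-6-(3-methylbut-2-enyl)cyclohexa-2,4-dien-1-one acylated at C2 (both epimers at the ring sp3 carbon) | CC(C)=CCC1C(OCOC)=CC=C(C1=O)C(=O)[C@@H]1O[C@H]1c1cc(CC=C(C)C)c(OCOC)c(CC=C(C)C)c1 | intermediate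
11 | [2-hydroxy-4-(methoxymethoxy)-3-(3-methylbut-2-enyl)phenyl][(2R,3S)-3-[4-(methoxymethoxy)-3,5-bis(3-methylbut-2-enyl)phenyl]oxiran-2-yl]methanone | CC(C)=CCc1c(O)c(ccc1OCOC)C(=O)[C@@H]1O[C@H]1c1cc(CC=C(C)C)c(OCOC)c(CC=C(C)C)c1 | intermediate
12 | (2R,3R)-3-hydroxy-7-(methoxymethoxy)-2-[4-(methoxymethoxy)-3,5-bis(3-methylbut-2-enyl)phenyl]-8-(3-methylbut-2-enyl)chroman-4-one | CC(C)=CCc1cc([C@H]2Oc3c(ccc(OCOC)c3CC=C(C)C)C(=O)[C@@H]2O)cc(CC=C(C)C)c1OCOC | intermediate
13 | (2R,3R)-3,7-dihydroxy-2-[4-hydroxy-3,5-bis(3-methylbut-2-enyl)phenyl]-8-(3-methylbut-2-enyl)chroman-4-one | CC(C)=CCc1cc([C@H]2Oc3c(ccc(O)c3CC=C(C)C)C(=O)[C@@H]2O)cc(CC=C(C)C)c1O | target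

## Step count and risks

Total steps: 9. Longest linear sequence: 7 steps (1 → 2 → 3 → 4 → 8 → 9 → 12 → 13).

**Step 8 (Proposed new method).** The tertiary allyl–oxygen bond may break heterolytically, with loss of isoprene or non-concerted allyl transfer. The oxirane may open by ionisation or by acyl shift before the phenol arrives. The cascade may also stall after the sigmatropic shift. The fallback separates the two events and uses known chemistry. It sets out from 4 and rejoins the route at 13.
- Heating 4 in PhMe at 110 °C should give, by aromatic Claisen rearrangement, 1-[2-hydroxy-4-(methoxymethoxy)-3-(3-methylbut-2-enyl)phenyl]ethanone F1.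
- MOMCl with NaH in DMF should convert it into 1-[2,4-bis(methoxymethoxy)-3-(3-methylbut-2-enyl)phenyl]ethanone F2.
- Claisen–Schmidt condensation with 7 (KOH, EtOH) should give the tris-MOM E-chalcone F3.
- Juliá–Colonna epoxidation as in step 7 should give the tris-MOM (2R,3S)-epoxy ketone F4.
- HCl in MeOH at 40–50 °C should remove the three MOM groups and let the freed 2'-phenol close ring C on the epoxide, the established chalcone-epoxide route to trans-dihydroflavonols, giving 13 directly.

**Step 7.** Conjugate addition to a hindered, electron-rich enone may be slow, and facial selectivity inside the polypeptide may be poor. The fallback builds the oxirane by C–C bond formation instead of oxidation. It sets out from 4 and rejoins the route at 9.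
- Chlorination of the lithium enolate of 4 (LiHMDS, THF, −78 °C, then N-chlorosuccinimide) should give 2-chloro-1-[4-(methoxymethoxy)-2-(2-methylbut-3-en-2-yloxy)phenyl]ethanone F5.
- An asymmetric Darzens reaction of F5 with aldehyde 7 under a cinchona-derived quaternary ammonium phase-transfer catalyst (LiOH·H2O, CH2Cl2, low temperature) should give the trans-epoxy ketone 9. The pseudoenantiomeric catalyst that leads to the (αR,βS) series is chosen.

**Step 2.** O-Alkylation of a hydrogen-bonded, hindered phenol may be poor, with the propargylic electrophile consumed by elimination instead. The fallback removes the chelate before the etherification. It sets out from 2 and rejoins the route at 3.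
- NaBH4 in MeOH should reduce the ketone to 2-(1-hydroxyethyl)-5-(methoxymethoxy)phenol F6, whose phenol is no longer deactivated by the acyl group.
- The copper-catalysed propargylation of step 2 should then take the phenol selectively and give 1-[4-(methoxymethoxy)-2-(2-methylbut-3-yn-2-yloxy)phenyl]ethanol F7.
- MnO2 in CH2Cl2 should reoxidise the benzylic alcohol to 3.

Further compounds

F1 | step 8 | 1-[2-hydroxy-4-(methoxymethoxy)-3-(3-methylbut-2-enyl)phenyl]ethanone | CC(=O)c1ccc(OCOC)c(CC=C(C)C)c1O
F2 | step 8 | 1-[2,4-bis(methoxymethoxy)-3-(3-methylbut-2-enyl)phenyl]ethanone | CC(=O)c1ccc(OCOC)c(CC=C(C)C)c1OCOC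
F3 | step 8 | (2E)-1-[2,4-bis(methoxymethoxy)-3-(3-methylbut-2-enyl)phenyl]-3-[4-(methoxymethoxy)-3,5-bis(3-methylbut-2-enyl)phenyl]prop-2-en-1-one | COCOc1ccc(C(=O)/C=C/c2cc(CC=C(C)C)c(OCOC)c(CC=C(C)C)c2)c(OCOC)c1CC=C(C)C
F4 | step 8 | [2,4-bis(methoxymethoxy)-3-(3-methylbut-2-enyl)phenyl][(2R,3S)-3-[4-(methoxymethoxy)-3,5-bis(3-methylbut-2-enyl)phenyl]oxiran-2-yl]methanone | COCOc1ccc(C(=O)[C@@H]2O[C@H]2c2cc(CC=C(C)C)c(OCOC)c(CC=C(C)C)c2)c(OCOC)c1CC=C(C)C
F5 | step 7 | 2-chloro-1-[4-(methoxymethoxy)-2-(2-methylbut-3-en-2-yloxy)phenyl]ethanone | O=C(CCl)c1ccc(OCOC)cc1OC(C)(C)C=C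
F6 | step 2 | 2-(1-hydroxyethyl)-5-(methoxymethoxy)phenol (racemic) | CC(O)c1ccc(OCOC)cc1O
F7 | step 2 | 1-[4-(methoxymethoxy)-2-(2-methylbut-3-yn-2-yloxy)phenyl]ethanol (racemic) | CC(O)c1ccc(OCOC)cc1OC(C)(C)C#C
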